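**Plan**

- Numbering (bicyclo[3.3.1]nonane): C1 is the bridgehead carrying isobutyryl, C2–C3–C4 the enolised 1,3-diketone bridge, C5 the prenyl bridgehead, C6H2–C7H–C8Me2 the three-carbon bridge, C9 the bridging ketone.
- Retrosynthesis: cut C3–prenyl (back to C3–H, and from there to a C3 isobutyryl group), cut C7–prenyl (back to C7–SePh), then cut C1–C8. This opens ring C1–C8–C7–C6–C5–C9 to a monocyclic dearomatised 2,4-diisobutyryl-6,6-diprenyl phloroglucinol; the acyl and prenyl bonds to the phloroglucinol ring are cut last.
- Enabling feature: the C6–C7–C8 bridge is a prenyl group on C5 whose tertiary carbon C8 is bonded to the acyl-bearing carbon C1. With a second isobutyryl group on C3, the opened monocycle has a twofold axis through C5, so either prenyl alkene and either acyl-bearing carbon lead to the same bicycle.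
- Forward: phloroglucinol is diacylated, dearomatised by gem-diprenylation and closed once by PhSe+ (the only ring-forming step); then SePh is exchanged for prenyl at C7 and isobutyryl for H, then prenyl, at C3.
- Stereochemistry: C7 comes from the alkene face selected by a chiral hydrogen-bond donor in the seleniranium closure; C1 and C5 follow from anti opening in a chair (SePh exo); the radical exchange at C7 keeps the exo configuration.

Key step: step 3

Assumption: enolised di- and triketones are drawn as single tautomers although they interconvert; which antipode of the squaramide gives the 7S series has to be settled by a trial run, and that antipode is meant.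

Step 1
Reactants: 1 phloroglucinol; 2 isobutyryl chloride
Product: 4 2,4-diisobutyrylphloroglucinol [1,1'-(2,4,6-trihydroxy-1,3-phenylene)bis(2-methylpropan-1-one)], via monoacyl phloroglucinol 3 (not isolated)
Conditions: 2 (2.2 equiv), AlCl3 (4 equiv), PhNO2, 0 to 65 °C; aq. HCl work-up
Reagents that add atoms: isobutyryl chloride (2), CC(C)C(Cl)=O
Why: Friedel–Crafts C-acylation of the very electron-rich ring should occur twice at this stoichiometry, since the first chelated acyl group deactivates only moderately while a third acylation is slow.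

Step 2
Reactants: 4 2,4-diisobutyrylphloroglucinol; 5 prenyl bromide
Product: 7 3,5-dihydroxy-2,4-bis(2-methylpropanoyl)-6,6-bis(3-methylbut-2-en-1-yl)cyclohexa-2,4-dien-1-one (achiral), via monoprenyl diacylphloroglucinol 6 (not isolated)
Conditions: 5 (2.2 equiv), NaOMe (3 equiv), MeOH, −10 to 0 °C; dilute HCl work-up
Reagents that add atoms: prenyl bromide (5), CC(C)=CCBr
Why: Dearomative double C-alkylation of the phloroglucinolate (the gem-dialkylation used for hop beta-acids) should place both prenyl groups on the only unsubstituted ring carbon, the second alkylation breaking aromaticity to give the vinylogous-acid trione; no stereocentre is formed.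

Step 3
Reactants: 7 the diprenyl trione; 8 N-(phenylseleno)phthalimide
Product: 10 4-hydroxy-8,8-dimethyl-5-(3-methylbut-2-en-1-yl)-1,3-bis(2-methylpropanoyl)-7-exo-(phenylselanyl)bicyclo[3.3.1]non-3-ene-2,9-dione (7S; C1 and C5 arranged in space as in 19), via seleniranium ion 9 (not isolated)
Conditions: 8 (1.0 equiv), chiral squaramide hydrogen-bond donor (tert-leucine arylpyrrolidine amide arm, 3,5-bis(trifluoromethyl)phenyl arm; 10 mol%), HCl (10 mol%, Et2O solution), toluene/CH2Cl2, −40 °C
Reagents that add atoms: N-(phenylseleno)phthalimide (8), O=C1c2ccccc2C(=O)N1[Se]c1ccccc1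
Why: Proposed new method: HCl-activated 8 should deliver PhSe+ reversibly to a prenyl alkene of 7 to give seleniranium ion 9, held as an ion pair with the squaramide-bound chloride while the acidic triketone hydrogen-bonds to the same catalyst, and the enol carbon C1 opens the ion at its tertiary carbon C8 from the face anti to selenium, forming the C1–C8 bond. The closest known reactions are hydrogen-bond-donor-catalysed enantioselective selenoetherifications that run by dynamic kinetic resolution of seleniranium ions, and Lewis-acid-promoted PhSe+ closures of prenyl groups onto beta-dicarbonyl enol carbons; a triketone carbon nucleophile under chiral ion-pair control has not been shown. Ring C1–C8–C7–C6–C5–C9 closes in the 6-endo mode with respect to the former alkene (Markovnikov opening) through a chair. C7 is set by the alkene face that carries selenium in the cyclising ion pair, hence by the catalyst; C1 and C5 follow from C7, because anti opening in the chair puts SePh equatorial (exo) and the one-carbon bridge can only span C1 and C5 cis. The step needs carbon to win over the enol oxygen and one alkene face to react: the twofold symmetry of 7 makes both prenyl groups and both acyl-bearing carbons lead to the same bicycle, O-cyclised selenoethers are tertiary alkyl esters of a vinylogous acid that should re-ionise under the HCl co-catalyst and drain into the irreversible C–C closure, and one equivalent of 8 leaves the second prenyl group untouched.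

Step 4
Reactants: 11 allyl phenyl sulfone
Product: 13 2-methylbut-3-en-2-yl phenyl sulfone, via monomethyl allyl sulfone 12 (not isolated)
Conditions: n-BuLi (1.05 equiv), THF, −78 °C; MeI (1.1 equiv); then n-BuLi (1.05 equiv), −78 °C; MeI (1.2 equiv), to rt
Reagents that add atoms: methyl iodide, CI
Why: Alkylation of a sulfonyl-stabilised allyl anion occurs at the carbon next to sulfur, so two deprotonation–methylation cycles in one flask should give the tertiary sulfone.

Step 5
Reactants: 10 the 7-exo selenide; 13 2-methylbut-3-en-2-yl phenyl sulfone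
Product: 14 4-hydroxy-8,8-dimethyl-5,7-bis(3-methylbut-2-en-1-yl)-1,3-bis(2-methylpropanoyl)bicyclo[3.3.1]non-3-ene-2,9-dione (7-exo prenyl; C1, C5 and C7 as in 19)
Conditions: 13 (3 equiv), Bu3SnSnBu3 (1.5 equiv), benzene, hν (sunlamp), 40 °C
Reagents that add atoms: 2-methylbut-3-en-2-yl phenyl sulfone (13), C=CC(C)(C)S(=O)(=O)c1ccccc1
Why: In this Keck-type radical allylation by SH2' transfer from an allyl sulfone, Bu3Sn• abstracts PhSe from C7, the secondary C7 radical adds to the terminal CH2 of 13 and loss of PhSO2• (which regenerates Bu3Sn• from the ditin) leaves the prenyl group, the reagent approaching the exo face because the endo face of C7 is walled off by the C2–C3–C4 bridge, so the exo (7S) configuration is kept.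

Step 6
Reactants: 14 the 3-isobutyryl 5,7-diprenyl compound
Product: 17 4-hydroxy-8,8-dimethyl-5,7-bis(3-methylbut-2-en-1-yl)-1-(2-methylpropanoyl)bicyclo[3.3.1]non-3-ene-2,9-dione (C3–H; C1, C5 and C7 as in 19), via 3-chloro-3-isobutyryl trione 15 (not isolated), via 3-chloro enol 16 (not isolated)
Conditions: NCS (1.0 equiv), NaHCO3, CH2Cl2, 0 °C; then K2CO3, MeOH, 0 °C to rt; then AcOH, Zn dust, rt
Reagents that add atoms: none
Why: In this chlorination, retro-Claisen and dechlorination sequence, C-chlorination at C3 makes the otherwise alkoxide-inert enolised triketone non-enolisable, methoxide then attacks the less hindered exocyclic isobutyryl carbonyl and expels the stabilised 3-chloro-1,3-dione enolate (the C1 isobutyryl group stays because a bridgehead carbanion is a poor leaving group), and zinc in acetic acid reduces the C–Cl bond (also that of any 3,3-dichloride) without touching a stereocentre.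

Step 7
Reactants: 17 the C3–H dione; 18 prenyl acetate
Product: 19 (1R,5R,7S)-4-hydroxy-8,8-dimethyl-3,5,7-tris(3-methylbut-2-en-1-yl)-1-(2-methylpropanoyl)bicyclo[3.3.1]non-3-ene-2,9-dione (target)
Conditions: Pd(PPh3)4 (5 mol%), 18 (1.1 equiv), DBU (1.1 equiv), THF, rt
Reagents that add atoms: prenyl acetate (18), CC(C)=CCOC(C)=O
Why: In this Tsuji–Trost allylation the soft enolate of the cyclic 1,3-dione should attack the unsubstituted terminus of the 1,1-dimethylallyl palladium complex with C3, O-prenylation being reversible under zerovalent palladium, to give the linear prenyl group; no stereocentre is formed.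

**Compound list**

1 | phloroglucinol (benzene-1,3,5-triol) | Oc1cc(O)cc(O)c1 | starting material
2 | isobutyryl chloride (2-methylpropanoyl chloride) | CC(C)C(Cl)=O | starting material
3 | 2-methyl-1-(2,4,6-trihydroxyphenyl)propan-1-one (monoacyl stage, not isolated) | CC(C)C(=O)c1c(O)cc(O)cc1O | intermediate
4 | 2,4-diisobutyrylphloroglucinol, 1,1'-(2,4,6-trihydroxy-1,3-phenylene)bis(2-methylpropan-1-one) | CC(C)C(=O)c1c(O)cc(O)c(C(=O)C(C)C)c1O | intermediate
5 | prenyl bromide (1-bromo-3-methylbut-2-ene) | CC(C)=CCBr | starting material
6 | 2,4-diisobutyryl-6-prenylphloroglucinol (monoprenyl stage, not isolated) | CC(C)=CCc1c(O)c(C(=O)C(C)C)c(O)c(C(=O)C(C)C)c1O | intermediate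
7 | 3,5-dihydroxy-2,4-bis(2-methylpropanoyl)-6,6-bis(3-methylbut-2-en-1-yl)cyclohexa-2,4-dien-1-one (achiral) | CC(C)C(=O)C1=C(O)C(C(=O)C(C)C)=C(O)C(CC=C(C)C)(CC=C(C)C)C1=O | intermediate
8 | N-(phenylseleno)phthalimide, 2-(phenylselanyl)isoindoline-1,3-dione | O=C1c2ccccc2C(=O)N1[Se]c1ccccc1 | starting material
9 | seleniranium ion of 7: one prenyl alkene bridged by PhSe+ on the face that leads to 7S (ring carbon C6 of the trione left undefined because the tautomers interconvert; not isolated) | CC(C)C(=O)C1=C(O)C(C(=O)C(C)C)=C(O)C(CC=C(C)C)(C[C@@H]2[Se+](c3ccccc3)C2(C)C)C1=O | intermediate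
10 | 4-hydroxy-8,8-dimethyl-5-(3-methylbut-2-en-1-yl)-1,3-bis(2-methylpropanoyl)-7-exo-(phenylselanyl)bicyclo[3.3.1]non-3-ene-2,9-dione, 7S, bridgeheads arranged as in 19 | CC(C)C(=O)C1=C(O)[C@@]2(CC=C(C)C)C[C@H]([Se]c3ccccc3)C(C)(C)[C@@](C(=O)C(C)C)(C1=O)C2=O | intermediate
11 | allyl phenyl sulfone (prop-2-en-1-ylsulfonylbenzene) | C=CCS(=O)(=O)c1ccccc1 | starting material
12 | but-3-en-2-yl phenyl sulfone (racemic, not isolated) | C=CC(C)S(=O)(=O)c1ccccc1 | intermediate
13 | 2-methylbut-3-en-2-yl phenyl sulfone | C=CC(C)(C)S(=O)(=O)c1ccccc1 | intermediate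
14 | 4-hydroxy-8,8-dimethyl-5,7-bis(3-methylbut-2-en-1-yl)-1,3-bis(2-methylpropanoyl)bicyclo[3.3.1]non-3-ene-2,9-dione, 7-exo prenyl, C1, C5 and C7 as in 19 | CC(C)C(=O)C1=C(O)[C@@]2(CC=C(C)C)C[C@H](CC=C(C)C)C(C)(C)[C@@](C(=O)C(C)C)(C1=O)C2=O | intermediate
15 | 3-chloro-8,8-dimethyl-5,7-bis(3-methylbut-2-en-1-yl)-1,3-bis(2-methylpropanoyl)bicyclo[3.3.1]nonane-2,4,9-trione (C3 configuration undefined, not isolated) | CC(C)C(=O)C1(Cl)C(=O)[C@@]2(CC=C(C)C)C[C@H](CC=C(C)C)C(C)(C)[C@@](C(=O)C(C)C)(C1=O)C2=O | intermediate
16 | 3-chloro-4-hydroxy-8,8-dimethyl-5,7-bis(3-methylbut-2-en-1-yl)-1-(2-methylpropanoyl)bicyclo[3.3.1]non-3-ene-2,9-dione (not isolated) | ClC1=C(O)[C@@]2(CC=C(C)C)C[C@H](CC=C(C)C)C(C)(C)[C@@](C(=O)C(C)C)(C1=O)C2=O | intermediate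
17 | 4-hydroxy-8,8-dimethyl-5,7-bis(3-methylbut-2-en-1-yl)-1-(2-methylpropanoyl)bicyclo[3.3.1]non-3-ene-2,9-dione, C1, C5 and C7 as in 19 | C1=C(O)[C@@]2(CC=C(C)C)C[C@H](CC=C(C)C)C(C)(C)[C@@](C(=O)C(C)C)(C1=O)C2=O | intermediate
18 | prenyl acetate (3-methylbut-2-en-1-yl acetate) | CC(C)=CCOC(C)=O | starting material
19 | (1R,5R,7S)-4-hydroxy-8,8-dimethyl-3,5,7-tris(3-methylbut-2-en-1-yl)-1-(2-methylpropanoyl)bicyclo[3.3.1]non-3-ene-2,9-dione | CC(C)=CCC1=C(O)[C@@]2(CC=C(C)C)C[C@H](CC=C(C)C)C(C)(C)[C@@](C(=O)C(C)C)(C1=O)C2=O | target

**Step count and risks**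

Total step count: 7. Longest linear sequence: 6 (steps 1, 2, 3, 5, 6, 7 from phloroglucinol); step 4 makes the prenyl-transfer reagent.

Steps most likely to fail:

1. Step 3 (the one new method of the route). The enol oxygen may capture the seleniranium ion and not revert at low temperature, and the catalyst may discriminate the alkene faces poorly because the strongly acidic substrate can itself activate 8 (racemic background). Fallback with known chemistry and no chiral catalyst: starting from 7, the closure is run under equilibrating Lewis-acid conditions (8, SnCl4, CH2Cl2, −78 to −20 °C), the established way to close prenyl groups onto beta-dicarbonyl carbons with PhSe+, which should give the racemic 7-exo selenide F1. Resolution of F1 by preparative chromatography on a chiral stationary phase returns the route to 10.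

2. Step 6. Electrophilic chlorine may attack a prenyl alkene (chloroetherification with the neighbouring enol oxygen) in competition with C3, or methoxide may open the ring at C4 in place of removing the exocyclic acyl group. Fallback: starting from 14, C3 is made quaternary with the prenyl group itself instead of chlorine. Tsuji–Trost C-prenylation (Pd(PPh3)4, 18, DBU, THF) should give the non-enolisable 3-isobutyryl-3-prenyl compound F2, whose isobutyryl group is then removed by retro-Claisen methanolysis (K2CO3, MeOH). This arrives directly at 19, so that 17 and step 7 are not needed.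

3. Step 5. Addition of the hindered C7 radical to the sulfone may be slow, so that hydrogen abstraction (simple reduction at C7) takes over, or the acidic triketone may protodestannylate the ditin. Fallback: starting from 10, Keck allylation (allylSnBu3, AIBN, benzene, 80 °C) should give the 7-exo-allyl compound F3. Cross-metathesis with 2-methyl-2-butene (second-generation Grubbs catalyst RuCl2(=CHPh)(PCy3)(H2IMes), CH2Cl2, 40 °C) then turns allyl into prenyl and rejoins the route at 14.

Further compounds
F1 | step 3 | racemic 4-hydroxy-8,8-dimethyl-5-(3-methylbut-2-en-1-yl)-1,3-bis(2-methylpropanoyl)-7-exo-(phenylselanyl)bicyclo[3.3.1]non-3-ene-2,9-dione (relative configuration shown) | CC(C)C(=O)C1=C(O)[C@@]2(CC=C(C)C)C[C@H]([Se]c3ccccc3)C(C)(C)[C@@](C(=O)C(C)C)(C1=O)C2=O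
F2 | step 6 | 8,8-dimethyl-3,5,7-tris(3-methylbut-2-en-1-yl)-1,3-bis(2-methylpropanoyl)bicyclo[3.3.1]nonane-2,4,9-trione (C3 configuration undefined; C1, C5 and C7 as in 19) | CC(C)=CCC1(C(=O)C(C)C)C(=O)[C@@]2(CC=C(C)C)C[C@H](CC=C(C)C)C(C)(C)[C@@](C(=O)C(C)C)(C1=O)C2=O
F3 | step 5 | 7-exo-allyl-4-hydroxy-8,8-dimethyl-5-(3-methylbut-2-en-1-yl)-1,3-bis(2-methylpropanoyl)bicyclo[3.3.1]non-3-ene-2,9-dione (C1, C5 and C7 as in 14) | CC(C)C(=O)C1=C(O)[C@@]2(CC=C(C)C)C[C@H](CC=C)C(C)(C)[C@@](C(=O)C(C)C)(C1=O)C2=O
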